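**Retrosynthetic overview**

1. The last operations are hydrogenolysis of all benzyl ethers and of a C8 bromine cap, preceded by inversion of C3 of the top unit (oxidation to the ketone, then hydride delivery anti to the two α-aryl groups on C2 and C4).
2. C4(top)–C8(middle) is cut to a capped (+)-catechin C4 cation and a digalloylated dimer; attack trans to the 3β-hydroxyl gives 4α. C4(middle)–C8(bottom) is cut to a 4-alkoxy-epicatechin and epicatechin, both as benzyl ethers; this gives 4β.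
3. Middle and bottom units are one building block, tetra-O-benzylepicatechin, made once. Its C2 and C3 are set together by hydrogenation of the racemising flavan-3-one under dynamic kinetic resolution.
4. Ring C of that block is closed through C3–C4. The enabling feature: on ring A, O1 (on C8a) and C4 (on C4a) are ortho, and C3 carries a heteroatom next to the aryl-bearing C2. A salicylaldehyde (O1–H, C4 = CHO) and an aryl nitroalkene (C2=C3–NO2, nitro as masked C3 oxygen) therefore join O1–C2 and then C3–C4 in one cascade.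
5. Order of ring formation: rings A and B are bought; ring C of the bottom/middle block is formed in step 2; the three rings of the top unit come intact with (+)-catechin; no ring is formed after the couplings.

Key step: step 2

Remark: the stereodescriptors are read as top unit 2R,3R,4S (C4–C8 bond cis to the C3 hydroxyl, 4α), middle unit 2R,3R with a 4β bond, bottom unit 2R,3R; the nitrostyrene and 3,4,5-tris(benzyloxy)benzoic acid are taken as purchasable.

**Route**

Step 1
Reactants: 1 2,4,6-trihydroxybenzaldehyde; 2 benzyl bromide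
Product: 3 4,6-bis(benzyloxy)-2-hydroxybenzaldehyde
Conditions: BnBr (2.1 equiv), K2CO3, DMF, 0 °C to rt
Reagents that add atoms: benzyl bromide, BrCc1ccccc1
Why: Williamson ether synthesis; the 4-hydroxyl and then one ortho hydroxyl are alkylated, while the last ortho hydroxyl is held in a hydrogen bond to the formyl group and should stay free as the future O1.

Step 2
Reactants: 3 4,6-bis(benzyloxy)-2-hydroxybenzaldehyde; 4 (E)-1,2-bis(benzyloxy)-4-(2-nitroethenyl)benzene
Product: 7 rac-5,7-bis(benzyloxy)-2-[3,4-bis(benzyloxy)phenyl]-3-nitro-2H-chromene, via oxa-Michael adduct 5 (not isolated), via nitro-aldol adduct 6 (not isolated)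
Conditions: DABCO (0.5 equiv), MeCN, 60 °C
Reagents that add atoms: none
Why: DABCO deprotonates the only free phenol of 3, whose oxygen (future O1) adds to the β-carbon of nitroalkene 4 (future C2) to give nitronate 5; the nitronate carbon (C3) then attacks the ortho formyl carbon (C4) in an intramolecular Henry addition, and E1cB loss of water from 6 makes the sequence irreversible. The closest known reaction type is the tandem oxa-Michael–Henry–dehydration of salicylaldehydes with β-nitrostyrenes to 2-aryl-3-nitro-2H-chromenes. Ring C is closed in a 6-(enolexo)-exo-trig mode through the C3–C4 bond. The only stereocentre that survives, C2, forms without control and is left racemic on purpose, because it becomes the enolisable α-carbon of ketone 9 and is set together with C3 in step 4; the two other centres of 6 vanish on dehydration. The step needs O-attack of the phenoxide and closure to the six-membered ring only: the benzyl ethers on O5 and O7 leave O1 as the single nucleophilic oxygen, and the formyl group ortho to it is the only electrophile within reach of C3. The nitro group polarises C2=C3 for the oxygen addition, stabilises the C3 carbanion for the ring closure, and is the latent C3 oxygen.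

Step 3
Reactants: 7 rac-5,7-bis(benzyloxy)-2-[3,4-bis(benzyloxy)phenyl]-3-nitro-2H-chromene
Product: 9 rac-5,7-bis(benzyloxy)-2-[3,4-bis(benzyloxy)phenyl]chroman-3-one, via ketimine 8 (not isolated)
Conditions: Fe powder, AcOH/THF/H2O, 60 °C
Reagents that add atoms: water, O
Why: Dissolving-metal reduction of a conjugated nitroalkene (reductive Nef-type conversion): the C3=C4–NO2 unit is reduced to the enamine, which tautomerises to imine 8 and is hydrolysed in the aqueous acid, so that C4 ends as CH2 and C3 as C=O; C2 stays racemic, as intended.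

Step 4
Reactants: 9 rac-5,7-bis(benzyloxy)-2-[3,4-bis(benzyloxy)phenyl]chroman-3-one
Product: 10 (2R,3R)-5,7-bis(benzyloxy)-2-[3,4-bis(benzyloxy)phenyl]chroman-3-ol (5,7,3',4'-tetra-O-benzylepicatechin)
Conditions: H2 (10 atm), RuCl2[(S)-xylBINAP][(S)-DAIPEN] (1 mol %), tBuOK (10 mol %), iPrOH/toluene, 25 °C
Reagents that add atoms: none
Why: Noyori asymmetric hydrogenation with dynamic kinetic resolution, as known for 2-aryl cycloalkanones and α-aryloxy ketones: C2–H (α to the ketone, benzylic, O-substituted) should epimerise under the base faster than reduction, and the chiral catalyst should reduce one enantiomer by hydride delivery to C3 anti to the C2 aryl group, setting C2 (R) and C3 (R) in the cis relation; the hand of the catalyst is to be confirmed on a small scale and the mirror-image complex used if the opposite sense is found.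

Step 5
Reactants: 10 5,7,3',4'-tetra-O-benzylepicatechin (one part of the batch); 11 2-ethoxyethanol
Product: 12 (2R,3R,4S)-5,7,3',4'-tetra-O-benzyl-4-(2-ethoxyethoxy)epicatechin (4β-alkoxy)
Conditions: DDQ (2 equiv), 2-ethoxyethanol (excess), CH2Cl2, rt
Reagents that add atoms: 2-ethoxyethanol, CCOCCO
Why: Oxidative benzylic etherification: DDQ removes hydride from C4, whose cation is stabilised by the 5- and 7-benzyloxy groups, and the alcohol should add from the β face trans to the 3α-hydroxyl; C4 is only a leaving-group centre here.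

Step 6
Reactants: 12 (2R,3R,4S)-tetra-O-benzyl-4-(2-ethoxyethoxy)epicatechin; 10 5,7,3',4'-tetra-O-benzylepicatechin (4 equiv)
Product: 13 octa-O-benzyl procyanidin B2 [tetra-O-benzylepicatechin-(4β→8)-tetra-O-benzylepicatechin]
Conditions: TMSOTf (0.5 equiv), CH2Cl2, –78 °C
Reagents that add atoms: none
Why: SN1 interflavan coupling (Friedel–Crafts alkylation): the ionised C4 of 12 should be attacked by C8 of 10, the A-ring position next to O1 that benzylated flavan-3-ols use, from the β face trans to the 3α-hydroxyl, which sets the 4β centre of the middle unit; the excess of 10 limits further chain growth and is recovered.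

Step 7
Reactants: 13 octa-O-benzyl procyanidin B2; 14 3,4,5-tris(benzyloxy)benzoic acid (excess)
Product: 15 octa-O-benzyl procyanidin B2 3,3'-bis[3,4,5-tris(benzyloxy)benzoate]
Conditions: DCC, DMAP, CH2Cl2, rt
Reagents that add atoms: 3,4,5-tris(benzyloxy)benzoic acid, OC(=O)c1cc(OCc2ccccc2)c(OCc2ccccc2)c(OCc2ccccc2)c1
Why: Steglich esterification of both secondary 3-hydroxyls at oxygen, so both C3 centres keep their configuration; the hindered upper hydroxyl needs excess reagent.

Step 8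
Reactants: 16 (+)-catechin; 2 benzyl bromide
Product: 17 5,7,3',4'-tetra-O-benzyl-(+)-catechin
Conditions: BnBr (4.4 equiv), K2CO3, DMF, 0 °C to rt
Reagents that add atoms: benzyl bromide, BrCc1ccccc1
Why: Williamson ether synthesis; carbonate deprotonates only the four phenols, so the 3-hydroxyl stays free and C2/C3 are untouched.

Step 9
Reactants: 17 5,7,3',4'-tetra-O-benzyl-(+)-catechin; 18 N-bromosuccinimide
Product: 19 8-bromo-5,7,3',4'-tetra-O-benzyl-(+)-catechin
Conditions: NBS (1.0 equiv), CH2Cl2, –40 °C to rt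
Reagents that add atoms: N-bromosuccinimide, O=C1CCC(=O)N1Br
Why: Electrophilic aromatic bromination, which for benzylated flavan-3-ols goes to C8; the bromine caps the nucleophilic position of the top unit so that it cannot self-condense or be extended in step 11.

Step 10
Reactants: 19 8-bromo-5,7,3',4'-tetra-O-benzyl-(+)-catechin; 11 2-ethoxyethanol
Product: 20 (2R,3S,4S)-8-bromo-5,7,3',4'-tetra-O-benzyl-4-(2-ethoxyethoxy)catechin
Conditions: DDQ (2 equiv), 2-ethoxyethanol (excess), CH2Cl2, rt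
Reagents that add atoms: 2-ethoxyethanol, CCOCCO
Why: Oxidative benzylic etherification as in step 5; the alcohol should add axially from the β face, and the configuration of this leaving-group centre does not matter for step 11.

Step 11
Reactants: 20 (2R,3S,4S)-8-bromo-tetra-O-benzyl-4-(2-ethoxyethoxy)catechin (1.5 equiv); 15 octa-O-benzyl procyanidin B2 3,3'-bis[3,4,5-tris(benzyloxy)benzoate]
Product: 21 protected trimer, top unit 3β-OH free
Conditions: TMSOTf (0.5 equiv), CH2Cl2, –78 to –40 °C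
Reagents that add atoms: none
Why: SN1 interflavan coupling: the C4 cation of the catechin unit should be attacked by C8 of the upper unit of 15 (the free A-ring position next to O1) from the α face, trans to the 3β-hydroxyl, which sets C4 of the top unit cis to its C2 aryl group (4α).

Step 12
Reactants: 21 protected trimer with free 3β-OH in the top unit
Product: 22 protected trimer with a C3 ketone in the top unit (2R,4R; 2,4-cis-diaryl)
Conditions: Dess–Martin periodinane, wet CH2Cl2, rt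
Reagents that add atoms: none
Why: Dess–Martin oxidation of the only free hydroxyl under non-basic conditions, which should leave the enolisable C2 and C4 centres of the top unit untouched.

Step 13
Reactants: 22 protected trimer with a C3 ketone in the top unit
Product: 23 protected trimer with top unit (2R,3R,4R), 3α-OH, all-cis
Conditions: L-selectride, LiBr, THF, –78 °C; then H2O
Reagents that add atoms: none
Why: Substrate-controlled ketone reduction with a bulky hydride: both aryl substituents on C2 and C4 lie on the α face, so hydride should enter from the β face and give the 3α-alcohol (R); the gallate esters are not reduced at –78 °C.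

Step 14
Reactants: 23 protected trimer with all-cis top unit
Product: 24 CNP0279403.2
Conditions: H2 (1 atm), Pd(OH)2/C, Et3N (1.1 equiv), THF/MeOH/H2O, rt
Reagents that add atoms: none
Why: Hydrogenolysis of the eighteen benzyl ethers and of the C8–Br bond; esters, interflavan bonds and all stereocentres are not affected, and Et3N takes up HBr, which would otherwise cleave the acid-labile interflavan bonds.

**Compound list**

1 | 2,4,6-trihydroxybenzaldehyde | O=Cc1c(O)cc(O)cc1O | starting material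
2 | benzyl bromide | BrCc1ccccc1 | starting material
3 | 4,6-bis(benzyloxy)-2-hydroxybenzaldehyde | O=Cc1c(O)cc(OCc2ccccc2)cc1OCc1ccccc1 | intermediate
4 | (E)-1,2-bis(benzyloxy)-4-(2-nitroethenyl)benzene | [O-][N+](=O)/C=C/c1ccc(OCc2ccccc2)c(OCc2ccccc2)c1 | starting material
5 | rac-2-{1-[3,4-bis(benzyloxy)phenyl]-2-nitroethoxy}-4,6-bis(benzyloxy)benzaldehyde (oxa-Michael adduct) | O=Cc1c(OC(C[N+](=O)[O-])c2ccc(OCc3ccccc3)c(OCc3ccccc3)c2)cc(OCc2ccccc2)cc1OCc1ccccc1 | intermediate (not isolated)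
6 | 5,7-bis(benzyloxy)-2-[3,4-bis(benzyloxy)phenyl]-3-nitrochroman-4-ol (nitro-aldol adduct, mixture of stereoisomers) | OC1c2c(OCc3ccccc3)cc(OCc3ccccc3)cc2OC(c2ccc(OCc3ccccc3)c(OCc3ccccc3)c2)C1[N+](=O)[O-] | intermediate (not isolated)
7 | rac-5,7-bis(benzyloxy)-2-[3,4-bis(benzyloxy)phenyl]-3-nitro-2H-chromene | [O-][N+](=O)C1=Cc2c(OCc3ccccc3)cc(OCc3ccccc3)cc2OC1c1ccc(OCc2ccccc2)c(OCc2ccccc2)c1 | intermediate
8 | rac-5,7-bis(benzyloxy)-2-[3,4-bis(benzyloxy)phenyl]chroman-3-imine | N=C1Cc2c(OCc3ccccc3)cc(OCc3ccccc3)cc2OC1c1ccc(OCc2ccccc2)c(OCc2ccccc2)c1 | intermediate (not isolated)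
9 | rac-5,7-bis(benzyloxy)-2-[3,4-bis(benzyloxy)phenyl]chroman-3-one | O=C1Cc2c(OCc3ccccc3)cc(OCc3ccccc3)cc2OC1c1ccc(OCc2ccccc2)c(OCc2ccccc2)c1 | intermediate
10 | (2R,3R)-5,7,3',4'-tetra-O-benzylepicatechin | O[C@@H]1Cc2c(OCc3ccccc3)cc(OCc3ccccc3)cc2O[C@@H]1c1ccc(OCc2ccccc2)c(OCc2ccccc2)c1 | intermediate
11 | 2-ethoxyethanol | CCOCCO | starting material
12 | (2R,3R,4S)-5,7,3',4'-tetra-O-benzyl-4-(2-ethoxyethoxy)epicatechin | O[C@@H]1[C@@H](OCCOCC)c2c(OCc3ccccc3)cc(OCc3ccccc3)cc2O[C@@H]1c1ccc(OCc2ccccc2)c(OCc2ccccc2)c1 | intermediate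
13 | octa-O-benzyl procyanidin B2 | O[C@@H]1[C@@H](c2c(OCc3ccccc3)cc(OCc3ccccc3)c3c2O[C@H](c2ccc(OCc4ccccc4)c(OCc4ccccc4)c2)[C@H](O)C3)c2c(OCc3ccccc3)cc(OCc3ccccc3)cc2O[C@@H]1c1ccc(OCc2ccccc2)c(OCc2ccccc2)c1 | intermediate
14 | 3,4,5-tris(benzyloxy)benzoic acid | OC(=O)c1cc(OCc2ccccc2)c(OCc2ccccc2)c(OCc2ccccc2)c1 | starting material
15 | octa-O-benzyl procyanidin B2 3,3'-bis[3,4,5-tris(benzyloxy)benzoate] | O=C(O[C@@H]1[C@@H](c2c(OCc3ccccc3)cc(OCc3ccccc3)c3c2O[C@H](c2ccc(OCc4ccccc4)c(OCc4ccccc4)c2)[C@H](OC(=O)c2cc(OCc4ccccc4)c(OCc4ccccc4)c(OCc4ccccc4)c2)C3)c2c(OCc3ccccc3)cc(OCc3ccccc3)cc2O[C@@H]1c1ccc(OCc2ccccc2)c(OCc2ccccc2)c1)c1cc(OCc2ccccc2)c(OCc2ccccc2)c(OCc2ccccc2)c1 | intermediate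
16 | (+)-catechin, (2R,3S) | O[C@H]1Cc2c(O)cc(O)cc2O[C@@H]1c1ccc(O)c(O)c1 | starting material
17 | 5,7,3',4'-tetra-O-benzyl-(+)-catechin | O[C@H]1Cc2c(OCc3ccccc3)cc(OCc3ccccc3)cc2O[C@@H]1c1ccc(OCc2ccccc2)c(OCc2ccccc2)c1 | intermediate
18 | N-bromosuccinimide | O=C1CCC(=O)N1Br | starting material
19 | 8-bromo-5,7,3',4'-tetra-O-benzyl-(+)-catechin | O[C@H]1Cc2c(OCc3ccccc3)cc(OCc3ccccc3)c(Br)c2O[C@@H]1c1ccc(OCc2ccccc2)c(OCc2ccccc2)c1 | intermediate
20 | (2R,3S,4S)-8-bromo-5,7,3',4'-tetra-O-benzyl-4-(2-ethoxyethoxy)catechin | O[C@H]1[C@@H](OCCOCC)c2c(OCc3ccccc3)cc(OCc3ccccc3)c(Br)c2O[C@@H]1c1ccc(OCc2ccccc2)c(OCc2ccccc2)c1 | intermediate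
21 | protected trimer, top unit catechin-type (3β-OH, 4α-linked, 8-Br) | O=C(O[C@@H]1[C@@H](c2c(OCc3ccccc3)cc(OCc3ccccc3)c3c2O[C@H](c2ccc(OCc4ccccc4)c(OCc4ccccc4)c2)[C@H](OC(=O)c2cc(OCc4ccccc4)c(OCc4ccccc4)c(OCc4ccccc4)c2)C3)c2c(OCc3ccccc3)cc(OCc3ccccc3)c([C@@H]3c4c(OCc5ccccc5)cc(OCc5ccccc5)c(Br)c4O[C@H](c4ccc(OCc5ccccc5)c(OCc5ccccc5)c4)[C@H]3O)c2O[C@@H]1c1ccc(OCc2ccccc2)c(OCc2ccccc2)c1)c1cc(OCc2ccccc2)c(OCc2ccccc2)c(OCc2ccccc2)c1 | intermediate
22 | protected trimer, top unit C3 ketone | O=C(O[C@@H]1[C@@H](c2c(OCc3ccccc3)cc(OCc3ccccc3)c3c2O[C@H](c2ccc(OCc4ccccc4)c(OCc4ccccc4)c2)[C@H](OC(=O)c2cc(OCc4ccccc4)c(OCc4ccccc4)c(OCc4ccccc4)c2)C3)c2c(OCc3ccccc3)cc(OCc3ccccc3)c([C@@H]3c4c(OCc5ccccc5)cc(OCc5ccccc5)c(Br)c4O[C@H](c4ccc(OCc5ccccc5)c(OCc5ccccc5)c4)C3=O)c2O[C@@H]1c1ccc(OCc2ccccc2)c(OCc2ccccc2)c1)c1cc(OCc2ccccc2)c(OCc2ccccc2)c(OCc2ccccc2)c1 | intermediate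
23 | protected trimer, top unit (2R,3R,4R) all-cis, 3α-OH | O=C(O[C@@H]1[C@@H](c2c(OCc3ccccc3)cc(OCc3ccccc3)c3c2O[C@H](c2ccc(OCc4ccccc4)c(OCc4ccccc4)c2)[C@H](OC(=O)c2cc(OCc4ccccc4)c(OCc4ccccc4)c(OCc4ccccc4)c2)C3)c2c(OCc3ccccc3)cc(OCc3ccccc3)c([C@@H]3c4c(OCc5ccccc5)cc(OCc5ccccc5)c(Br)c4O[C@H](c4ccc(OCc5ccccc5)c(OCc5ccccc5)c4)[C@@H]3O)c2O[C@@H]1c1ccc(OCc2ccccc2)c(OCc2ccccc2)c1)c1cc(OCc2ccccc2)c(OCc2ccccc2)c(OCc2ccccc2)c1 | intermediate
24 | CNP0279403.2 | O=C(O[C@@H]1[C@@H](c2c(O)cc(O)c3c2O[C@H](c2ccc(O)c(O)c2)[C@H](OC(=O)c2cc(O)c(O)c(O)c2)C3)c2c(O)cc(O)c([C@@H]3c4c(O)cc(O)cc4O[C@H](c4ccc(O)c(O)c4)[C@@H]3O)c2O[C@@H]1c1ccc(O)c(O)c1)c1cc(O)c(O)c(O)c1 | target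

**Step count and risks**

Total steps: 14. Longest linear sequence: 11 steps (steps 1–7 and 11–14); steps 8–10 form the side branch from (+)-catechin.

Steps most likely to fail:

Step 4. The catalyst may discriminate the two ketone enantiomers and faces insufficiently, or the base may degrade the ketone before it is reduced. The fallback sets out from 9. Reduction with L-selectride (THF, –78 °C, hydride anti to the C2 aryl group) should give the racemic 2,3-cis alcohol F1. Acylation with (1S)-camphanic chloride (Et3N, DMAP, CH2Cl2) gives the diastereomeric esters, the (2R,3R)-camphanate F2 and the (2S,3S)-camphanate F3, which are separated by crystallisation or chromatography. Saponification of F2 (LiOH, THF/MeOH/H2O) comes back to the route at 10.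

Step 11. Facial selectivity at C4 of the top unit may be poor, and attack by the hindered, twice-acylated dimer may be slow or go to C6 while the electrophile decomposes. The fallback sets out from 20 and 13. Silylation of 20 (TBSOTf, 2,6-lutidine, CH2Cl2) gives the 3-O-TBS electrophile F4, whose bulky 3β-silyloxy group reinforces α attack. Coupling of F4 with the non-acylated, more nucleophilic dimer 13 (TMSOTf, CH2Cl2, –78 °C) gives the trimer diol F5. Esterification of both free 3-hydroxyls with 14 (DCC, DMAP) gives the silylated digallate F6, and cleavage of the silyl ether (HF·pyridine, THF, 0 °C) comes back to the route at 21.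

Step 3. Reduction may stall at the oxime or run on to the amine, and the electron-rich ketone may be lost in hot acid. The fallback sets out from 7. Conjugate reduction with NaBH4 (THF/MeOH, 0 °C) gives the 3-nitroflavan F7; its nitronate (NaOMe, MeOH) is converted with buffered aqueous TiCl3/NH4OAc (reductive Nef reaction) into the ketone, which comes back to the route at 9.

**Further compounds**

F1 | step 4 | racemic 2,3-cis-5,7,3',4'-tetra-O-benzylflavan-3-ol (both enantiomers) | O[C@@H]1Cc2c(OCc3ccccc3)cc(OCc3ccccc3)cc2O[C@@H]1c1ccc(OCc2ccccc2)c(OCc2ccccc2)c1.O[C@H]1Cc2c(OCc3ccccc3)cc(OCc3ccccc3)cc2O[C@H]1c1ccc(OCc2ccccc2)c(OCc2ccccc2)c1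
F2 | step 4 | (2R,3R)-5,7,3',4'-tetra-O-benzylepicatechin 3-O-(1S)-camphanate | O=C(O[C@@H]1Cc2c(OCc3ccccc3)cc(OCc3ccccc3)cc2O[C@@H]1c1ccc(OCc2ccccc2)c(OCc2ccccc2)c1)[C@@]12CC[C@@](C)(C(=O)O1)C2(C)C
F3 | step 4 | (2S,3S)-5,7,3',4'-tetra-O-benzyl-ent-epicatechin 3-O-(1S)-camphanate | O=C(O[C@H]1Cc2c(OCc3ccccc3)cc(OCc3ccccc3)cc2O[C@H]1c1ccc(OCc2ccccc2)c(OCc2ccccc2)c1)[C@@]12CC[C@@](C)(C(=O)O1)C2(C)C
F4 | step 11 | (2R,3S,4S)-8-bromo-5,7,3',4'-tetra-O-benzyl-3-O-(tert-butyldimethylsilyl)-4-(2-ethoxyethoxy)catechin | CC(C)(C)[Si](C)(C)O[C@H]1[C@@H](OCCOCC)c2c(OCc3ccccc3)cc(OCc3ccccc3)c(Br)c2O[C@@H]1c1ccc(OCc2ccccc2)c(OCc2ccccc2)c1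
F5 | step 11 | protected trimer diol, top unit 3-O-TBS, middle and bottom 3-OH free | O[C@@H]1[C@@H](c2c(OCc3ccccc3)cc(OCc3ccccc3)c3c2O[C@H](c2ccc(OCc4ccccc4)c(OCc4ccccc4)c2)[C@H](O)C3)c2c(OCc3ccccc3)cc(OCc3ccccc3)c([C@@H]3c4c(OCc5ccccc5)cc(OCc5ccccc5)c(Br)c4O[C@H](c4ccc(OCc5ccccc5)c(OCc5ccccc5)c4)[C@H]3O[Si](C)(C)C(C)(C)C)c2O[C@@H]1c1ccc(OCc2ccccc2)c(OCc2ccccc2)c1
F6 | step 11 | protected trimer digallate, top unit 3-O-TBS | O=C(O[C@@H]1[C@@H](c2c(OCc3ccccc3)cc(OCc3ccccc3)c3c2O[C@H](c2ccc(OCc4ccccc4)c(OCc4ccccc4)c2)[C@H](OC(=O)c2cc(OCc4ccccc4)c(OCc4ccccc4)c(OCc4ccccc4)c2)C3)c2c(OCc3ccccc3)cc(OCc3ccccc3)c([C@@H]3c4c(OCc5ccccc5)cc(OCc5ccccc5)c(Br)c4O[C@H](c4ccc(OCc5ccccc5)c(OCc5ccccc5)c4)[C@H]3O[Si](C)(C)C(C)(C)C)c2O[C@@H]1c1ccc(OCc2ccccc2)c(OCc2ccccc2)c1)c1cc(OCc2ccccc2)c(OCc2ccccc2)c(OCc2ccccc2)c1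
F7 | step 3 | rac-5,7-bis(benzyloxy)-2-[3,4-bis(benzyloxy)phenyl]-3-nitrochroman (mixture of 2,3-isomers) | [O-][N+](=O)C1Cc2c(OCc3ccccc3)cc(OCc3ccccc3)cc2OC1c1ccc(OCc2ccccc2)c(OCc2ccccc2)c1
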